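Unprotected, symmetric 2-methoxyresorcinol 1 and acrylic acid 2 are annulated on a sulfonic acid resin, through hydroxy acid 3, to 7-hydroxy-8-methoxy-3,4-dihydrocoumarin 4, which octadecan-1-ol 5 opens to target 6. Ring carbons are C1 (chain-bearing), C2 (OH), C3 (OMe), C4 (OH), C5 and C6; the chain runs C7, C8 to carbonyl C9. The disconnection cuts C1–C7 and the bond from the C2 oxygen to C9, that is, the six-membered lactone ring. The key step makes both bonds and this ring in one operation. It exploits the mirror symmetry of the C2–C3–C4 oxygen triad: C1 and C5 are equivalent, each ortho to one hydroxyl and para to the other, so one regioisomer forms and the lactone tags the C2 oxygen.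

Key step: step 1

Remark on the chemistry: the target has no stereocentre and needs no protecting group; the whole route is two steps, so the risk ranking at the end can cover only these two.

Step 1
Reactants: 1 2-methoxyresorcinol; 2 acrylic acid
Product: 4 7-hydroxy-8-methoxy-3,4-dihydrocoumarin, via ring-open hydroxy acid 3 (not isolated)
Conditions: 2 (1.1 equiv), Amberlyst-15 (dry polystyrene sulfonic acid resin, H+ form), toluene, reflux, Dean–Stark, N2; hot filtration
Reagents that add atoms: none
Why: The resin protonates 2 at the carbonyl oxygen, C1 of 1 (ortho to the C2 hydroxyl, para to the C4 hydroxyl) adds to the beta carbon C7 in a Friedel–Crafts conjugate hydroarylation, and rearomatisation gives hydroxy acid 3. The C2 hydroxyl then attacks the activated carboxyl carbon C9 in a 6-exo-trig acyl substitution (acid-catalysed lactonisation) and azeotropic removal of water carries 3 on to lactone 4; the reverse order, O-acylation followed by 6-endo-trig ring alkylation, would converge on the same lactone. The closest known reaction type is the acid-mediated condensation of resorcinols with acrylic acid to 7-hydroxy-3,4-dihydrocoumarins, a formal (3+3) annulation. No stereocentre is formed. The step needs site selectivity and mono-annulation: C1 and C5 are related by the mirror plane through C3 and C6 and are each activated by two hydroxyls, whereas C6 is only para to the methoxy group, and once the C2 oxygen is acylated its donation to C5 is weakened while 2 is held near one equivalent. A resin acid in a non-polar medium should be too weak to generate an acylium ion from 2, which disfavours ring C-acylation.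

Step 2
Reactants: 4 7-hydroxy-8-methoxy-3,4-dihydrocoumarin; 5 octadecan-1-ol
Product: 6 octadecyl 3-(2,4-dihydroxy-3-methoxyphenyl)propanoate
Conditions: 5 (4 equiv, melt), MsOH (5 mol %), neat, 75 °C, N2; then EtOAc, aq NaHCO3 wash before concentration
Reagents that add atoms: none
Why: Acid-catalysed ring-opening transesterification (alcoholysis of an aryl lactone): the phenolic leaving group makes 4 an activated ester, the roughly 3 M alcohol of the melt should push the equilibrium to the open alkyl ester, the free phenols and the methyl ether are inert, and neutralising the acid before isolation should prevent relactonisation.

Compound list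
1 | 2-methoxyresorcinol (2-methoxybenzene-1,3-diol) | COc1c(O)cccc1O | starting material
2 | acrylic acid (prop-2-enoic acid) | C=CC(=O)O | starting material
3 | 3-(2,4-dihydroxy-3-methoxyphenyl)propanoic acid (ring-open hydroxy acid, not isolated in step 1) | OC(=O)CCc1ccc(O)c(OC)c1O | intermediate
4 | 7-hydroxy-8-methoxy-3,4-dihydrocoumarin (7-hydroxy-8-methoxychroman-2-one) | O=C1CCc2ccc(O)c(OC)c2O1 | intermediate
5 | octadecan-1-ol | CCCCCCCCCCCCCCCCCCO | starting material
6 | octadecyl 3-(2,4-dihydroxy-3-methoxyphenyl)propanoate | CCCCCCCCCCCCCCCCCCOC(=O)CCc1ccc(O)c(OC)c1O | target

Total step count: 2
Longest linear sequence: 2 steps (1 to 4 to 6)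

Steps most likely to fail (only two steps exist, so both are ranked)

1. Step 1 (key step). What may go wrong: ring C-acylation competing with conjugate addition, polymerisation of the acrylic acid before it is captured, or a second annulation at C5 of the product. Fallback, setting out from 1 and coming back at 4: a Pechmann-type coumarin synthesis of 1 with ethyl propiolate (ZnCl2, dioxane, 100 °C) should give 7-hydroxy-8-methoxycoumarin F1, again as a single regioisomer because of the symmetry of 1. Hydrogenation of the lactone-ring C=C bond of F1 (H2 1 atm, 10% Pd/C, EtOAc, rt) should then deliver 4. The C1–C7 and O–C9 bonds are the same as in the main route, but the ring is built at the unsaturated oxidation level and reduced afterwards.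

2. Step 2. What may go wrong: incomplete ring opening because the equilibrium is not driven far enough in the melt, or relactonisation with loss of the alcohol during work-up and purification. Fallback, setting out from 4 and coming back at 6: saponification of 4 (KOH, degassed aq THF, 0 °C to rt; then cold aq HCl to pH 3, extraction) should give acid 3, this time isolated. Chemoselective SN2 O-alkylation of its carboxylate (KHCO3, 1-bromooctadecane, DMF, 50 °C) then forms the ester at the alkyl carbon instead of the acyl carbon. The phenols stay protonated under bicarbonate, and the step no longer depends on an equilibrium. The only compound on this path, 3, is already in the compound list.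

Further compounds
F1 | step 1 | 7-hydroxy-8-methoxycoumarin | O=C1C=Cc2ccc(O)c(OC)c2O1
F0 | step 2 | none | none
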